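**Plan**

1. Ring numbering used here: O1, C2 (side chain), C3(Br), C4(=O), C5(Br), C6(Br). Going backwards, the C6–Br bond is cut first (to C6–H) and the side-chain ketone is taken back to a TBS-protected carbinol; the ring is then cut at C2–C3 and O1–C6.
2. Enabling feature: C3–C4–C5 is a 1,3-dibromoacetone unit, C6 is a formyl-level enol-ether carbon and C2 is an acyl-level carbon bound to O1. The ring is therefore a C3–C6 1-methoxy-3-siloxydiene carrying both α-bromines plus a C2/O1 acid chloride.
3. Forward: diene 6 from 4-methoxybut-3-en-2-one (steps 1–3), acid chloride 9 from 2-hydroxybutanoic acid (steps 4–5), C-acylation and closure of the only ring (step 6), then C6 zincation–bromination, desilylation and oxidation (steps 7–9).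
4. The acyl partner is used as the α-silyloxy rather than the α-oxo acid chloride. The acid chloride is then the only electrophilic carbonyl in step 6, and no enolisable ketone is present when C6–H is metalated. Br2 addition/elimination on the free propanoyl compound is avoided because the ketone α-position would be brominated as well.
5. Stereochemistry: the target has no stereocentre; the diene geometries vanish on ring closure and the racemic carbinol centre is erased by the last oxidation.

Key step: step 6

Remark: the target is achiral, so no enantiocontrol is needed; compounds 7–14 are racemic at the side-chain carbinol carbon, which becomes the ketone in step 9.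

**Route**

Step 1
Reactants: 1 (E)-4-methoxybut-3-en-2-one
Product: 3 (Z)-3-bromo-4-methoxybut-3-en-2-one, via dibromide 2 (not isolated)
Conditions: Br2, CH2Cl2, −78 °C; then Et3N, −78 °C → rt
Reagents that add atoms: bromine, BrBr
Why: Anti-addition of bromine to the electron-rich enol ether double bond followed by amine-induced E1cB loss of HBr (acidic C3–H, bromide leaving from C4) is the standard bromination–dehydrobromination route to α-bromo-β-alkoxy enones and places the first bromine on the future C5.

Step 2
Reactants: 3 (Z)-3-bromo-4-methoxybut-3-en-2-one
Product: 5 (Z)-1,3-dibromo-4-methoxybut-3-en-2-one, via silyl dienol ether 4 (not isolated)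
Conditions: LiHMDS, THF, −78 °C; TMSCl; then NBS, −78 → 0 °C
Reagents that add atoms: N-bromosuccinimide, O=C1CCC(=O)N1Br
Why: Kinetic deprotonation of the methyl ketone and O-silylation give the cross-conjugated silyl dienol ether, whose terminal methylene is its most nucleophilic carbon and is brominated by NBS (α-bromination of a ketone through its silyl enol ether), so the second bromine lands on the future C3.

Step 3
Reactants: 5 (Z)-1,3-dibromo-4-methoxybut-3-en-2-one
Product: 6 (1Z,3Z)-2,4-dibromo-1-methoxy-3-(trimethylsilyloxy)buta-1,3-diene
Conditions: TMSOTf, Et3N, Et2O, 0 °C; filtered and concentrated under argon, used crude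
Reagents that add atoms: trimethylsilyl trifluoromethanesulfonate, C[Si](C)(C)OS(=O)(=O)C(F)(F)F
Why: Soft enolisation with a silyl triflate and a tertiary amine should convert the acidified bromomethyl ketone into its silyl enol ether faster than the amine is alkylated, and the O/Br-cis geometry expected for α-halo enol ethers has no bearing on the annulation.

Step 4
Reactants: 7 2-hydroxybutanoic acid (racemic)
Product: 8 tert-butyldimethylsilyl 2-[(tert-butyldimethylsilyl)oxy]butanoate
Conditions: TBSCl (2.3 equiv), imidazole, DMF, rt
Reagents that add atoms: tert-butyldimethylsilyl chloride, CC(C)(C)[Si](C)(C)Cl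
Why: Exhaustive silylation of an α-hydroxy acid with a silyl chloride and imidazole is routine and gives the silyl ether/silyl ester needed for neutral acid chloride formation.

Step 5
Reactants: 8 tert-butyldimethylsilyl 2-[(tert-butyldimethylsilyl)oxy]butanoate
Product: 9 2-[(tert-butyldimethylsilyl)oxy]butanoyl chloride
Conditions: (COCl)2, DMF (cat.), CH2Cl2, 0 °C → rt; volatiles removed, used directly
Reagents that add atoms: oxalyl chloride, O=C(Cl)C(Cl)=O
Why: Silyl esters are converted by oxalyl chloride and catalytic DMF (Vilsmeier-type activation) into acid chlorides with loss of the silyl chloride, CO and CO2 under neutral conditions that leave the secondary silyl ether intact.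

Step 6
Reactants: 6 (1Z,3Z)-2,4-dibromo-1-methoxy-3-(trimethylsilyloxy)buta-1,3-diene; 9 2-[(tert-butyldimethylsilyl)oxy]butanoyl chloride
Product: 11 3,5-dibromo-2-{1-[(tert-butyldimethylsilyl)oxy]propyl}-4H-pyran-4-one, via bromodiketone 10 (not isolated)
Conditions: ZnCl2 (1 equiv), CH2Cl2/Et2O, −20 °C → rt; then TFA (cat.), CH2Cl2, rt
Reagents that add atoms: none
Why: ZnCl2 activates the acid chloride, the bromine-bearing terminal carbon of the silyl enol ether attacks the acyl carbon (Mukaiyama-type C-acylation) and TMSCl is lost, which forms C2–C3 and gives the 2-bromo-1,3-diketone 10. Under catalytic TFA the enol oxygen of 10 adds to the methoxy-bearing β-carbon of the remaining bromoenone and methanol is expelled, which forms O1–C6 and leaves the aromatic 4-pyranone. The closest known reaction type is the acylation of 1-methoxy-3-silyloxybutadienes (or the corresponding enolates) with acid chlorides followed by acid-mediated cyclisation to γ-pyrones. The ring closes in a 6-endo-trig oxa-Michael addition followed by β-elimination. No stereocentre is created, and the racemic carbinol centre of 9 is only carried through. C- over O-acylation is secured by the silylated enol oxygen, attack through the terminal carbon by the push of the methoxy group through the diene, and attack at the acid chloride alone by holding the side-chain carbonyl at the silyl ether level; the mild Lewis acid should spare the TBS ether and avoid decarbonylation of the α-oxygenated acyl chloride.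

Step 7
Reactants: 11 3,5-dibromo-2-{1-[(tert-butyldimethylsilyl)oxy]propyl}-4H-pyran-4-one
Product: 13 2,3,5-tribromo-6-{1-[(tert-butyldimethylsilyl)oxy]propyl}-4H-pyran-4-one, via C6-zinc species 12 (not isolated)
Conditions: TMPZnCl·LiCl, THF, 0 °C → rt; then Br2, −40 °C
Reagents that add atoms: bromine, BrBr
Why: The only ring hydrogen, at C6, is flanked by the ring oxygen and the C5 bromine and should be removed by the hindered zinc amide (directed zincation of 4-pyranone-type heterocycles next to oxygen), while the side-chain methine is held in the ring plane by allylic strain against the C3 bromine and is not aligned for deprotonation; the covalent heteroarylzinc does not expel the neighbouring bromide and is cleaved by bromine (halodemetalation).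

Step 8
Reactants: 13 2,3,5-tribromo-6-{1-[(tert-butyldimethylsilyl)oxy]propyl}-4H-pyran-4-one
Product: 14 2,3,5-tribromo-6-(1-hydroxypropyl)-4H-pyran-4-one
Conditions: HF (48% aq.), MeCN, 0 °C → rt
Reagents that add atoms: none
Why: Aqueous HF in acetonitrile cleaves the secondary TBS ether by fluoride attack at silicon in an acidic, weakly nucleophilic medium, which should spare the C6 bromide (a vinylogous acyl bromide) that amine-buffered or basic fluoride sources would displace.

Step 9
Reactants: 14 2,3,5-tribromo-6-(1-hydroxypropyl)-4H-pyran-4-one
Product: 15 2,3,5-tribromo-6-propanoyl-4H-pyran-4-one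
Conditions: Dess–Martin periodinane, CH2Cl2, rt
Reagents that add atoms: none
Why: Dess–Martin oxidation of the secondary, ring-activated carbinol proceeds under neutral, non-nucleophilic conditions, removes the only stereocentre of the route and delivers the propanoyl ketone of the target.

**Compound list**

1 | (E)-4-methoxybut-3-en-2-one | CO/C=C/C(C)=O | starting material
2 | 3,4-dibromo-4-methoxybutan-2-one (racemic diastereomer mixture, not isolated) | COC(Br)C(Br)C(C)=O | intermediate
3 | (Z)-3-bromo-4-methoxybut-3-en-2-one | CO/C=C(Br)/C(C)=O | intermediate
4 | (Z)-2-bromo-1-methoxy-3-(trimethylsilyloxy)buta-1,3-diene (not isolated) | CO/C=C(Br)/C(=C)O[Si](C)(C)C | intermediate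
5 | (Z)-1,3-dibromo-4-methoxybut-3-en-2-one | CO/C=C(Br)/C(=O)CBr | intermediate
6 | (1Z,3Z)-2,4-dibromo-1-methoxy-3-(trimethylsilyloxy)buta-1,3-diene | CO/C=C(Br)/C(O[Si](C)(C)C)=C/Br | intermediate
7 | 2-hydroxybutanoic acid (racemic) | CCC(O)C(=O)O | starting material
8 | tert-butyldimethylsilyl 2-[(tert-butyldimethylsilyl)oxy]butanoate (racemic) | CCC(O[Si](C)(C)C(C)(C)C)C(=O)O[Si](C)(C)C(C)(C)C | intermediate
9 | 2-[(tert-butyldimethylsilyl)oxy]butanoyl chloride (racemic) | CCC(O[Si](C)(C)C(C)(C)C)C(Cl)=O | intermediate
10 | (Z)-2,4-dibromo-6-[(tert-butyldimethylsilyl)oxy]-1-methoxyoct-1-ene-3,5-dione (keto form shown, enolised, not isolated) | CO/C=C(Br)/C(=O)C(Br)C(=O)C(CC)O[Si](C)(C)C(C)(C)C | intermediate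
11 | 3,5-dibromo-2-{1-[(tert-butyldimethylsilyl)oxy]propyl}-4H-pyran-4-one (racemic) | CCC(O[Si](C)(C)C(C)(C)C)c1occ(Br)c(=O)c1Br | intermediate
12 | chlorido(3,5-dibromo-6-{1-[(tert-butyldimethylsilyl)oxy]propyl}-4-oxo-4H-pyran-2-yl)zinc (not isolated) | CCC(O[Si](C)(C)C(C)(C)C)c1oc([Zn]Cl)c(Br)c(=O)c1Br | intermediate
13 | 2,3,5-tribromo-6-{1-[(tert-butyldimethylsilyl)oxy]propyl}-4H-pyran-4-one (racemic) | CCC(O[Si](C)(C)C(C)(C)C)c1oc(Br)c(Br)c(=O)c1Br | intermediate
14 | 2,3,5-tribromo-6-(1-hydroxypropyl)-4H-pyran-4-one (racemic) | CCC(O)c1oc(Br)c(Br)c(=O)c1Br | intermediate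
15 | 2,3,5-tribromo-6-propanoyl-4H-pyran-4-one | CCC(=O)c1oc(Br)c(Br)c(=O)c1Br | target

**Step count**

Total steps: 9. Longest linear sequence: 7 (steps 1, 2, 3, 6, 7, 8, 9).

**Steps most likely to fail**

Step 6. The twice-brominated enol ether may acylate too slowly under a mild Lewis acid, and the electrophilic bromine on the doubly activated carbon of 10 may be transferred away before the ring closes. The fallback sets out from 3 and moves the C3 bromination behind ring formation. Compound 3 is deprotonated with LiHMDS (2 equiv, THF, −78 °C) and the lithium enolate is acylated with 9 to give (Z)-2-bromo-6-[(tert-butyldimethylsilyl)oxy]-1-methoxyoct-1-ene-3,5-dione F1. Catalytic TFA closes this to 5-bromo-2-{1-[(tert-butyldimethylsilyl)oxy]propyl}-4H-pyran-4-one F2. NBS in MeCN then brominates the one remaining nucleophilic ring carbon, C3, and the route is rejoined at 11.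

Step 7. Zincation at C6 may be incomplete or may compete with deprotonation of the side-chain methine, and the metalated ring may decompose before it meets bromine. The fallback sets out from 11 and uses electrophilic addition–elimination instead of deprotonation. Br2 in CH2Cl2 at 0 °C is added across C5=C6 to give 2,3,3,5-tetrabromo-6-{1-[(tert-butyldimethylsilyl)oxy]propyl}-2,3-dihydro-4H-pyran-4-one F3. Dehydrobromination with i-Pr2NEt (the hydrogen on the O-bearing carbon and one of the geminal bromines) returns the route at 13. With the side chain at the silyl ether level there is no ketone α-position to brominate.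

Step 3. Alkylation of the amine by the bromomethyl ketone and hydrolytic loss of the labile bromo silyl enol ether on isolation may leave too little diene. The fallback sets out from 5 and avoids the silyl enol ether: soft enolisation with MgBr2·OEt2 and i-Pr2NEt in CH2Cl2 in the presence of 9 acylates the magnesium enolate directly to 10. This is closed with catalytic TFA as in step 6, so the route is rejoined at 10 and then 11; no new compound is made.

**Further compounds**

F1 | step 6 | (Z)-2-bromo-6-[(tert-butyldimethylsilyl)oxy]-1-methoxyoct-1-ene-3,5-dione | CO/C=C(Br)/C(=O)CC(=O)C(CC)O[Si](C)(C)C(C)(C)C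
F2 | step 6 | 5-bromo-2-{1-[(tert-butyldimethylsilyl)oxy]propyl}-4H-pyran-4-one | CCC(O[Si](C)(C)C(C)(C)C)c1cc(=O)c(Br)co1
F3 | step 7 | 2,3,3,5-tetrabromo-6-{1-[(tert-butyldimethylsilyl)oxy]propyl}-2,3-dihydro-4H-pyran-4-one | CCC(O[Si](C)(C)C(C)(C)C)C1=C(Br)C(=O)C(Br)(Br)C(Br)O1
F0 | step 3 | none | none
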